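**Bending curves.** A pitfall waits in the alder and maple runs: reagent and substrate fall together in both, so the bend of a product curve does not tell the two apart. A slope can still be read. The rate of making product near 30 % conversion per catalyst charged, τ (a turnover frequency), reads 2.59 h⁻¹ across the alder readings around that level. The maple run gives 2.64 h⁻¹, so the two readings of τ lie close together at those two charges.

in all of them: substrate 0.41 M
- alder: reagent 0.82 M; free catalyst 25 mM; run made earlier
- maple: reagent 0.82 M; free catalyst 40 mM; run made earlier
- flask: reagent 0.820 M; free catalyst 18 mM

| run | time / h | product / % |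
|---|---|---|
| alder | 0.200 | 3.1 |
| alder | 0.667 | 12.7 |
| alder | 1.00 | 18.8 |
| alder | 1.50 | 27.0 |
| alder | 2.50 | 42.5 |
| maple | 0.500 | 13.9 |
| maple | 1.00 | 27.9 |
| maple | 1.33 | 37.0 |
| maple | 2.00 | 52.5 |
| maple | 2.50 | 62.8 |

(scatter of a reading: 0.5 percentage points)

- no earlier run changes the charge of reagent; that part of a forecast is a guess
- what is bound to the catalyst counts as converted

- factor on the rate of making product when 30 % of the substrate are converted if reagent is charged twice over
- factor on the rate when 30 % of the substrate are converted if free catalyst is charged at 2.0 mM instead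

**Bench note.** The flask is charged with substrate at 0.41 M, the smaller charge and so the limiting reagent in the usual term, with the species called reagent at 0.820 M and free catalyst at 18 mM. At 30 % conversion, one reagent spent per substrate leaves 0.697 M of the reagent charge unconsumed, and τ times the catalyst predicts 0.0466 M h⁻¹. At 2.0 mM, below both charges tried, this reckoning gives a factor of 0.111. Read no reagent order off the curves, since no earlier run varies that charge. For the doubled charge, a first-order reagent gives 2.18 and no dependence gives 1, so this reckoning takes the midpoint, 1.59, as a guess.

**The result.** The forecast gives 1.8 (1 to 2.3) for the doubled reagent and 0.12 (0.09 to 0.19) for the smaller catalyst charge, and says of the reagent: “No run varies the reagent charge, so this is a guess”. The flask gives 1.48 and 0.107.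

    reagent ⇌ dormant form (K = 0.672, k = 0.477 h⁻¹)
    catalyst intermediate C ⇌ by-product + catalyst intermediate D (K = 16.5 M, k = 64.3 h⁻¹)
    substrate + free catalyst ⇌ catalyst intermediate A (K = 98.1 M⁻¹, k = 180 M⁻¹ h⁻¹)
    catalyst intermediate B → catalyst intermediate C (k = 247 h⁻¹)
    reagent + catalyst intermediate A ⇌ catalyst intermediate B (K = 8.10 M⁻¹, k = 10.8 M⁻¹ h⁻¹)
    catalyst intermediate D ⇌ free catalyst + product (K = 0.470 M, k = 8.49 h⁻¹)

**Turnover again.** At 1.50 h the flask holds 53.6 % of its catalyst as catalyst intermediate A, more than the 34.1 % as catalyst intermediate D. τ times the flask's catalyst is 0.0466 M h⁻¹, and the flask makes product at 0.0472 M h⁻¹ when 30 % of its substrate are converted, at 2.01 h. For a charge of 2.0 mM, τ gives 0.00518 M h⁻¹, and the factor 0.107 puts that rate at 0.00505 M h⁻¹.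

The runs stem from a simulated flask for an exercise; noise was put on by code.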